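**Early times.** Early in the west run, target rises as starting material falls, and from 10.0 min both lie flat, with target at 50 % and starting material at 51 %. The south-west run flattens the same way. I take reagent as the limiting reagent and keep its ledger.

| flask | starting material | reagent | second substrate | precatalyst | remark | time |
|---|---|---|---|---|---|---|
| west | 0.11 M | 0.198 M | 0.11 M | 11 mM | run made earlier |  |
| south-west | 0.11 M | 0.198 M | 0.11 M | 16 mM | run made earlier |  |
| dawn | 0.11 M | 0.198 M | 0.110 M (fed, over 30 min) | 11 mM | all else is in the flask from the start; the feed brings no volume worth counting | 40 min |
| spring | 0.11 M | 0.198 M (fed, over 30 min) | 0.110 M | 11 mM | all else is in the flask from the start; the feed brings no volume worth counting | 40 min |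
| autumn | 0.11 M | 0.198 M | 0.110 M (fed, over 3.0 min) | 11 mM | all else is in the flask from the start; the feed brings no volume worth counting | 40 min |
| midnight | 0.11 M | 0.198 M | 0.110 M | 11 mM | everything together at the start | 40 min |

| run | time / min | target / % | starting material / % |
|---|---|---|---|
| west | 1.33 | 10 | 92 |
| west | 4.00 | 30 | 68 |
| west | 6.00 | 41 | 58 |
| west | 10.0 | 50 | 51 |
| west | 15.0 | 48 | 51 |
| west | 20.0 | 49 | 52 |
| west | 25.0 | 50 | 54 |
| south-west | 0.667 | 5 | 99 |
| south-west | 2.00 | 20 | 80 |
| south-west | 3.00 | 29 | 69 |
| south-west | 5.00 | 45 | 53 |
| south-west | 8.00 | 55 | 48 |
| south-west | 10.0 | 53 | 47 |
| south-west | 12.0 | 53 | 48 |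

(each reading ± 1.5 percentage points)

- reactions considered so far: starting material + reagent + catalyst -> catalyst + target; second substrate + reagent + catalyst -> catalyst + second product; precatalyst -> catalyst; 2 reagent -> homo dimer

1. the best flask by amount of target, in percent of the starting material charged; "all alike" if 1.5 percentage points covers them all (dawn / spring / autumn / midnight / all alike)
2. amount of target at the end, in percent of the starting material charged, dawn
3. amount of target at the end, in percent of the starting material charged, spring
4. amount of target at the end, in percent of the starting material charged, autumn
5. amount of target at the end, in percent of the starting material charged, midnight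

**The ledger.** The west run starts with 0.198 M of reagent. Target draws 0.0550 M. No reading shows the second substrate, so I assume that it draws reagent like starting material, which is another 0.0550 M. The balance, 0.0880 M, goes to homo dimer.

**The order.** Let b be the reagent concentration. The catalysed steps go as b and the dimer step as b squared, so at fixed substrates and catalyst the ratio of the dimer rate to the catalysed rate is proportional to b. The south-west run fits this: with 16 mM of precatalyst, more than west, its plateau reads 55 %.

**My reckoning.** I define the reagent coverage as the reagent charge divided by the sum of both substrate charges, 90.0 %. It is the fraction of each substrate converted if the two convert at the same fractional pace and the dimer draws nothing. Spring's feed lasts 30 min, longer than west took to reach its plateau, so I expect b to stay small and spring's target to land just under 90.0 %.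

**The forecast.** It names spring, with dawn 60 %, spring 69 %, autumn 51 % and midnight 50 %, on these grounds: “Spring keeps reagent low, suppressing dimer”. My figure for spring stands above its figure.

**The result.** The best flask is spring, with dawn 67.1 %, spring 87.4 %, autumn 50.6 % and midnight 49.6 %.

    starting material + reagent + catalyst → catalyst + target (k = 12.0 L² mol⁻² s⁻¹)
    second substrate + reagent + catalyst → catalyst + second product (k = 11.0 L² mol⁻² s⁻¹)
    precatalyst → catalyst (k = 0.00150 s⁻¹)
    2 reagent → homo dimer (k = 0.0150 L mol⁻¹ s⁻¹)

**Where they part.** The forecast and the flask differ most on spring, by 18 percentage points. The constants of the target step and the second product step are 12 L² mol⁻² s⁻¹ and 11 L² mol⁻² s⁻¹, a ratio of 1.09, while homo dimer at 40.0 min stands at 0.00352 M in spring against 0.0460 M in midnight. Spring's target of 87.4 % lies just below the coverage of 90.0 %.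

**Second flask.** The neighbour of spring charged with 0.44 M of second substrate has a coverage of 36.0 %. Its computed target is 37.9 %.

Readings and results are simulated from invented constants; scatter was added.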